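**Plan**

1. Numbering used throughout: terpenoid carbons C1–C11, ring A = C1–C5 and C10, ring B = C5–C10; OAc on C3, two methyls on C4, C6=O, C7=C8 with a methyl on C8, C11H2–O–coumarin on C9, methyl on C10.
2. Retrosynthesis: the C3 acetate and the C11–O aryl ether (umbelliferone) are cut first, the C7=C8 enone is traced back to a C6=C7 silyl enol ether and C11 to an ester, and then C5–C10 and C8–C9 are cut together.
3. Enabling feature: the C6 ketone, with C5–H on one side and C7=C8 on the other, is a latent 2-silyloxydiene C5=C6(OSi)–C7=C8, and C9=C10 with its methyl and C11 is a latent (E)-3-methyl-2-enoate held to C5 by the four carbons C1–C4, so a single intramolecular [4+2] closes rings A and B at once.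
4. Forward: the chain is built linearly from methyl geranate (C11, C9, C10 with its methyl, C1–C3) by oxidative cleavage, reverse prenylation with 3-methylbuta-1,2-diene (C4 with both methyls, C5, C6), hydroboration/oxidation, propenyl addition (C7, C8 with its methyl) and enol silylation; rings A and B then form together, and ester reduction, Mitsunobu etherification, dehydrogenation, desilylation and acetylation complete the target.
5. Stereochemistry: C3 (R) comes from the enantioselective reverse prenylation; C5, C9 and C10 come from the cycloaddition (E-enoate geometry, ester endo with the tether anti, chair tether with the C3 silyloxy group equatorial); the C8 centre formed on the way is erased by the dehydrogenation.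

Key step: step 9

Remark: atom labels C1–C11 in the text follow the terpenoid numbering above; locants inside compound names are IUPAC locants.
Remark: methyl geranate is used as the pure (2E) isomer, since this alkene geometry later fixes C9 against C10.
Remark: (R)-SEGPHOS is assumed to be the ligand antipode that directs the reverse-prenyl group to the Si face of aldehyde 3 (giving 6R); the sense is to be confirmed on 5 by Mosher ester analysis and (S)-SEGPHOS used instead should the opposite sense be found.

**Route**

Step 1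
Reactants: 1 methyl geranate [methyl (2E)-3,7-dimethylocta-2,6-dienoate]
Product: 3 methyl (2E)-3-methyl-6-oxohex-2-enoate, via ozonide 2 (not isolated)
Conditions: O3, CH2Cl2, Sudan Red 7B (indicator), −78 °C; then Me2S, −78 °C to rt
Reagents that add atoms: ozone, [O-][O+]=O
Why: Chemoselective ozonolysis: ozone attacks the electron-rich isopropylidene alkene far faster than the conjugated, electron-poor enoate, the dye marks the end point, and reduction of ozonide 2 with Me2S releases the aldehyde; no stereocentre is involved.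

Step 2
Reactants: 3 methyl (2E)-3-methyl-6-oxohex-2-enoate; 4 3-methylbuta-1,2-diene
Product: 5 methyl (2E,6R)-6-hydroxy-3,7,7-trimethylnona-2,8-dienoate
Conditions: π-allyl iridium C,O-benzoate catalyst preformed from [Ir(cod)Cl]2, (R)-SEGPHOS, 4-cyano-3-nitrobenzoic acid, allyl acetate and Cs2CO3 (5 mol%), i-PrOH (2 equiv), toluene, 50 °C, sealed tube
Reagents that add atoms: none
Why: Iridium-catalysed transfer-hydrogenative carbonyl reverse prenylation (Krische coupling): the iridium hydride formed from i-PrOH hydrometalates the allene to a 1,1-dimethylallyl iridium species that adds to the aldehyde at its substituted terminus through a closed six-membered transition state, forming C3–C4 with the gem-dimethyl group and the C5=C6 vinyl group, while the chiral ligand directs addition to the Si face so that C3 is set as R and the enoate is left alone.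

Step 3
Reactants: 5 methyl (2E,6R)-6-hydroxy-3,7,7-trimethylnona-2,8-dienoate
Product: 6 methyl (2E,6R)-6-[(tert-butyldimethylsilyl)oxy]-3,7,7-trimethylnona-2,8-dienoate
Conditions: TBSOTf, 2,6-lutidine, CH2Cl2, −78 to 0 °C
Reagents that add atoms: tert-butyldimethylsilyl trifluoromethanesulfonate, CC(C)(C)[Si](C)(C)OS(=O)(=O)C(F)(F)F
Why: Silyl triflate silylation is the standard way to protect a hindered secondary alcohol next to a quaternary carbon, and the TBS ether should survive the borane, chromium, silyl triflate, thermal, hydride and palladium steps before fluoride removes it at the end.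

Step 4
Reactants: 6 methyl (2E,6R)-6-[(tert-butyldimethylsilyl)oxy]-3,7,7-trimethylnona-2,8-dienoate
Product: 8 methyl (2E,6R)-6-[(tert-butyldimethylsilyl)oxy]-9-hydroxy-3,7,7-trimethylnon-2-enoate, via B-alkyl-9-BBN adduct 7 (not isolated)
Conditions: 9-BBN-H, THF, 0 °C to rt; then H2O2, aq NaOAc, 0 °C to rt
Reagents that add atoms: hydrogen peroxide, OO (9-borabicyclo[3.3.1]nonane, B1C2CCCC1CCC2, contributes atoms only to intermediate 7)
Why: Hydroboration–oxidation: the bulky borane adds boron to the terminal carbon of the monosubstituted alkene (anti-Markovnikov, reinforced by the neighbouring quaternary C4) and ignores the trisubstituted electron-poor enoate and the ester, and buffered peroxide oxidation of 7 gives the primary C6 alcohol without saponifying the methyl ester.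

Step 5
Reactants: 8 methyl (2E,6R)-6-[(tert-butyldimethylsilyl)oxy]-9-hydroxy-3,7,7-trimethylnon-2-enoate
Product: 9 methyl (2E,6R)-6-[(tert-butyldimethylsilyl)oxy]-3,7,7-trimethyl-9-oxonon-2-enoate
Conditions: Dess–Martin periodinane, NaHCO3, CH2Cl2, 0 °C to rt
Reagents that add atoms: none
Why: Dess–Martin oxidation takes the primary alcohol to the C6 aldehyde under buffered conditions that leave the silyl ether and the enoate untouched; no stereocentre lies alpha to the new carbonyl.

Step 6
Reactants: 9 methyl (2E,6R)-6-[(tert-butyldimethylsilyl)oxy]-3,7,7-trimethyl-9-oxonon-2-enoate; 10 (E)-1-bromoprop-1-ene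
Product: 12 methyl (2E,6R,10E)-6-[(tert-butyldimethylsilyl)oxy]-9-hydroxy-3,7,7-trimethyldodeca-2,10-dienoate (both epimers at the new carbinol carbon), via (E)-prop-1-enylchromium dichloride 11 (not isolated)
Conditions: CrCl2 (4 equiv), NiCl2 (2 mol%), DMF, rt
Reagents that add atoms: none (chromium dichloride, Cl[Cr]Cl, contributes atoms only to intermediate 11)
Why: Nozaki–Hiyama–Kishi coupling: nickel-catalysed insertion into the C–Br bond and transmetalation give alkenylchromium 11 with retention of the E geometry, which adds to the aldehyde and not to the ester; the carbinol centre forms without control and is removed in step 7.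

Step 7
Reactants: 12 methyl (2E,6R,10E)-6-[(tert-butyldimethylsilyl)oxy]-9-hydroxy-3,7,7-trimethyldodeca-2,10-dienoate
Product: 13 methyl (2E,6R,10E)-6-[(tert-butyldimethylsilyl)oxy]-3,7,7-trimethyl-9-oxododeca-2,10-dienoate
Conditions: Dess–Martin periodinane, NaHCO3, CH2Cl2, rt
Reagents that add atoms: none
Why: Dess–Martin oxidation of the allylic alcohol converges both carbinol epimers on the (E)-enone C6(=O)–C7=C8 without touching the alkene geometry.

Step 8
Reactants: 13 methyl (2E,6R,10E)-6-[(tert-butyldimethylsilyl)oxy]-3,7,7-trimethyl-9-oxododeca-2,10-dienoate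
Product: 14 methyl (2E,6R,8Z,10E)-6-[(tert-butyldimethylsilyl)oxy]-3,7,7-trimethyl-9-[(triethylsilyl)oxy]dodeca-2,8,10-trienoate
Conditions: TESOTf, Et3N, CH2Cl2, −78 to 0 °C; filtration through basic alumina
Reagents that add atoms: triethylsilyl trifluoromethanesulfonate, CC[Si](CC)(CC)OS(=O)(=O)C(F)(F)F
Why: Soft enolisation: O-silylation of the enone and deprotonation by Et3N at C5, the only alpha-methylene, gives the cross-conjugated 2-silyloxydiene, the Z enol ether being favoured because the quaternary C4 avoids the propenyl group (allylic strain), which puts the tether on the outside of the diene as step 9 requires, while the ester is not enolised.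

Step 9
Reactants: 14 methyl (2E,6R,8Z,10E)-6-[(tert-butyldimethylsilyl)oxy]-3,7,7-trimethyl-9-[(triethylsilyl)oxy]dodeca-2,8,10-trienoate
Product: 15 methyl (1R,2R,4aS,6R,8aR)-6-[(tert-butyldimethylsilyl)oxy]-2,5,5,8a-tetramethyl-4-[(triethylsilyl)oxy]-1,2,4a,5,6,7,8,8a-octahydronaphthalene-1-carboxylate (trans-fused; in terpenoid numbering 3α-OTBS, 5β-H, 8α-methyl, 9α-CO2Me, 10α-methyl, C6=C7 silyl enol ether)
Conditions: toluene (0.01 M), BHT (cat.), N,O-bis(trimethylsilyl)acetamide (cat.), 190 °C, sealed tube
Reagents that add atoms: none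
Why: A thermal, concerted but asynchronous normal-demand [4+2] joins the silyloxydiene C5=C6(OSiEt3)–C7=C8 to the (E)-enoate C9=C10, the nucleophilic enol-ether terminus C5 bonding to the beta-carbon C10 and C8 bonding to C9. The closest known reaction type is the type 1 intramolecular Diels–Alder reaction of 1,7,9-decatrienes that carry a 2-silyloxydiene, which delivers decalins with a regiodefined silyl enol ether. Ring B closes as the cyclohexene of the cycloaddition itself and keeps C6=C7 as the enol ether, while ring A closes in the fused mode as the six-membered ring made of C5, C10 and the four-carbon tether C1–C4, folded as a chair. Suprafacial addition to the (E)-enoate places the C9 ester cis to the C10 methyl group, and suprafacial addition to the (E)-propenyl terminus sets C8 (methyl cis to the ester in the endo mode), a centre that step 12 erases. The transition state with the ester endo and the tether anti puts C5–H trans to the C10 methyl group (trans fusion), and the chair tether with the C3 silyloxy group equatorial selects the diene face so that the C10 methyl group ends cis to the C3 oxygen, which relays the R configuration of C3 to C5, C9 and C10. The step needs reactivity at a trisubstituted dienophile beside the quaternary C4 and both endo and facial selectivity: the short tether, the gem-dimethyl (Thorpe–Ingold) effect and the electron-rich diene should supply the first, and the fixed E and Z alkene geometries together with the equatorial preference of the silyloxy group the second.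

Step 10
Reactants: 15 methyl (1R,2R,4aS,6R,8aR)-6-[(tert-butyldimethylsilyl)oxy]-2,5,5,8a-tetramethyl-4-[(triethylsilyl)oxy]-1,2,4a,5,6,7,8,8a-octahydronaphthalene-1-carboxylate
Product: 16 [(1R,2S,4aS,6R,8aS)-6-[(tert-butyldimethylsilyl)oxy]-2,5,5,8a-tetramethyl-4-[(triethylsilyl)oxy]-1,2,4a,5,6,7,8,8a-octahydronaphthalen-1-yl]methanol
Conditions: i-Bu2AlH, CH2Cl2, −78 to 0 °C; aq potassium sodium tartrate
Reagents that add atoms: none
Why: Hydride reduction of the ester to the primary C11 alcohol; silyl enol ethers and silyl ethers are inert to the aluminium hydride at low temperature, so the C6 ketone stays masked as its regiodefined enol ether and C9 is not epimerised.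

Step 11
Reactants: 16 [(1R,2S,4aS,6R,8aS)-6-[(tert-butyldimethylsilyl)oxy]-2,5,5,8a-tetramethyl-4-[(triethylsilyl)oxy]-1,2,4a,5,6,7,8,8a-octahydronaphthalen-1-yl]methanol; 17 umbelliferone (7-hydroxy-2H-chromen-2-one)
Product: 18 7-{[(1R,2S,4aS,6R,8aS)-6-[(tert-butyldimethylsilyl)oxy]-2,5,5,8a-tetramethyl-4-[(triethylsilyl)oxy]-1,2,4a,5,6,7,8,8a-octahydronaphthalen-1-yl]methoxy}-2H-chromen-2-one
Conditions: PPh3, DIAD, THF, 0 °C to rt
Reagents that add atoms: none
Why: Mitsunobu etherification: the phenol of umbelliferone is acidic enough to protonate the phosphine–azodicarboxylate betaine, and its phenoxide displaces the oxyphosphonium of the primary C11 carbinol by SN2, which touches no stereocentre.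

Step 12
Reactants: 18 7-{[(1R,2S,4aS,6R,8aS)-6-[(tert-butyldimethylsilyl)oxy]-2,5,5,8a-tetramethyl-4-[(triethylsilyl)oxy]-1,2,4a,5,6,7,8,8a-octahydronaphthalen-1-yl]methoxy}-2H-chromen-2-one
Product: 19 7-{[(1R,4aS,6R,8aS)-6-[(tert-butyldimethylsilyl)oxy]-2,5,5,8a-tetramethyl-4-oxo-1,4,4a,5,6,7,8,8a-octahydronaphthalen-1-yl]methoxy}-2H-chromen-2-one
Conditions: Pd(OAc)2 (1.2 equiv), MeCN, rt to 40 °C
Reagents that add atoms: none
Why: Saegusa–Ito oxidation: divalent palladium takes over the silyl enol ether as a C7-bound palladium enolate and syn beta-hydride elimination of the C8–H gives the C7=C8 enone and zerovalent palladium, the position of the alkene being dictated by the C6=C7 enol ether from step 9; the C8 centre disappears and C5 and C9 are untouched.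

Step 13
Reactants: 19 7-{[(1R,4aS,6R,8aS)-6-[(tert-butyldimethylsilyl)oxy]-2,5,5,8a-tetramethyl-4-oxo-1,4,4a,5,6,7,8,8a-octahydronaphthalen-1-yl]methoxy}-2H-chromen-2-one
Product: 20 7-{[(1R,4aS,6R,8aS)-6-hydroxy-2,5,5,8a-tetramethyl-4-oxo-1,4,4a,5,6,7,8,8a-octahydronaphthalen-1-yl]methoxy}-2H-chromen-2-one
Conditions: aq HF (48%), MeCN, 0 °C to rt
Reagents that add atoms: none
Why: Acidic fluoride cleavage of the secondary TBS ether; aqueous HF in MeCN is tolerated by the enone, the aryl alkyl ether and the coumarin lactone and, being non-basic, should avoid epimerisation at C5 or C9 and loss of the aryloxy group by vinylogous elimination.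

Step 14
Reactants: 20 7-{[(1R,4aS,6R,8aS)-6-hydroxy-2,5,5,8a-tetramethyl-4-oxo-1,4,4a,5,6,7,8,8a-octahydronaphthalen-1-yl]methoxy}-2H-chromen-2-one
Product: 21 7-{[(1R,4aS,6R,8aS)-6-(acetyloxy)-2,5,5,8a-tetramethyl-4-oxo-1,4,4a,5,6,7,8,8a-octahydronaphthalen-1-yl]methoxy}-2H-chromen-2-one (CNP0363962.1)
Conditions: Ac2O, pyridine, DMAP (cat.), CH2Cl2, rt
Reagents that add atoms: acetic anhydride, CC(=O)OC(C)=O
Why: DMAP-catalysed acylation of the equatorial secondary alcohol proceeds with retention at C3 under conditions too mild to enolise the enone, giving the target acetate.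

**Compound list**

1 | methyl geranate, methyl (2E)-3,7-dimethylocta-2,6-dienoate | COC(=O)/C=C(\C)CCC=C(C)C | starting material
2 | methyl (2E)-5-(5,5-dimethyl-1,2,4-trioxolan-3-yl)-3-methylpent-2-enoate (ozonide, not isolated) | COC(=O)/C=C(\C)CCC1OOC(C)(C)O1 | intermediate
3 | methyl (2E)-3-methyl-6-oxohex-2-enoate | COC(=O)/C=C(\C)CCC=O | intermediate
4 | 3-methylbuta-1,2-diene | CC(C)=C=C | starting material
5 | methyl (2E,6R)-6-hydroxy-3,7,7-trimethylnona-2,8-dienoate | COC(=O)/C=C(\C)CC[C@@H](O)C(C)(C)C=C | intermediate
6 | methyl (2E,6R)-6-[(tert-butyldimethylsilyl)oxy]-3,7,7-trimethylnona-2,8-dienoate | COC(=O)/C=C(\C)CC[C@@H](O[Si](C)(C)C(C)(C)C)C(C)(C)C=C | intermediate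
7 | methyl (2E,6R)-9-(9-borabicyclo[3.3.1]nonan-9-yl)-6-[(tert-butyldimethylsilyl)oxy]-3,7,7-trimethylnon-2-enoate (not isolated) | COC(=O)/C=C(\C)CC[C@@H](O[Si](C)(C)C(C)(C)C)C(C)(C)CCB1C2CCCC1CCC2 | intermediate
8 | methyl (2E,6R)-6-[(tert-butyldimethylsilyl)oxy]-9-hydroxy-3,7,7-trimethylnon-2-enoate | COC(=O)/C=C(\C)CC[C@@H](O[Si](C)(C)C(C)(C)C)C(C)(C)CCO | intermediate
9 | methyl (2E,6R)-6-[(tert-butyldimethylsilyl)oxy]-3,7,7-trimethyl-9-oxonon-2-enoate | COC(=O)/C=C(\C)CC[C@@H](O[Si](C)(C)C(C)(C)C)C(C)(C)CC=O | intermediate
10 | (E)-1-bromoprop-1-ene | C/C=C/Br | starting material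
11 | (E)-prop-1-enylchromium dichloride (not isolated) | C/C=C/[Cr](Cl)Cl | intermediate
12 | methyl (2E,6R,10E)-6-[(tert-butyldimethylsilyl)oxy]-9-hydroxy-3,7,7-trimethyldodeca-2,10-dienoate (both epimers at the carbinol carbon, left undefined in the SMILES) | COC(=O)/C=C(\C)CC[C@@H](O[Si](C)(C)C(C)(C)C)C(C)(C)CC(O)/C=C/C | intermediate
13 | methyl (2E,6R,10E)-6-[(tert-butyldimethylsilyl)oxy]-3,7,7-trimethyl-9-oxododeca-2,10-dienoate | COC(=O)/C=C(\C)CC[C@@H](O[Si](C)(C)C(C)(C)C)C(C)(C)CC(=O)/C=C/C | intermediate
14 | methyl (2E,6R,8Z,10E)-6-[(tert-butyldimethylsilyl)oxy]-3,7,7-trimethyl-9-[(triethylsilyl)oxy]dodeca-2,8,10-trienoate | COC(=O)/C=C(\C)CC[C@@H](O[Si](C)(C)C(C)(C)C)C(C)(C)/C=C(\O[Si](CC)(CC)CC)/C=C/C | intermediate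
15 | methyl (1R,2R,4aS,6R,8aR)-6-[(tert-butyldimethylsilyl)oxy]-2,5,5,8a-tetramethyl-4-[(triethylsilyl)oxy]-1,2,4a,5,6,7,8,8a-octahydronaphthalene-1-carboxylate | CC(C)(C)[Si](C)(C)O[C@@H]1CC[C@@]2(C)[C@H](C(=O)OC)[C@H](C)C=C(O[Si](CC)(CC)CC)[C@@H]2C1(C)C | intermediate
16 | [(1R,2S,4aS,6R,8aS)-6-[(tert-butyldimethylsilyl)oxy]-2,5,5,8a-tetramethyl-4-[(triethylsilyl)oxy]-1,2,4a,5,6,7,8,8a-octahydronaphthalen-1-yl]methanol | CC(C)(C)[Si](C)(C)O[C@@H]1CC[C@@]2(C)[C@H](CO)[C@H](C)C=C(O[Si](CC)(CC)CC)[C@@H]2C1(C)C | intermediate
17 | umbelliferone, 7-hydroxy-2H-chromen-2-one | O=c1ccc2ccc(O)cc2o1 | starting material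
18 | 7-{[(1R,2S,4aS,6R,8aS)-6-[(tert-butyldimethylsilyl)oxy]-2,5,5,8a-tetramethyl-4-[(triethylsilyl)oxy]-1,2,4a,5,6,7,8,8a-octahydronaphthalen-1-yl]methoxy}-2H-chromen-2-one | CC(C)(C)[Si](C)(C)O[C@@H]1CC[C@@]2(C)[C@H](COc3ccc4ccc(=O)oc4c3)[C@H](C)C=C(O[Si](CC)(CC)CC)[C@@H]2C1(C)C | intermediate
19 | 7-{[(1R,4aS,6R,8aS)-6-[(tert-butyldimethylsilyl)oxy]-2,5,5,8a-tetramethyl-4-oxo-1,4,4a,5,6,7,8,8a-octahydronaphthalen-1-yl]methoxy}-2H-chromen-2-one | CC(C)(C)[Si](C)(C)O[C@@H]1CC[C@@]2(C)[C@H](COc3ccc4ccc(=O)oc4c3)C(C)=CC(=O)[C@@H]2C1(C)C | intermediate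
20 | 7-{[(1R,4aS,6R,8aS)-6-hydroxy-2,5,5,8a-tetramethyl-4-oxo-1,4,4a,5,6,7,8,8a-octahydronaphthalen-1-yl]methoxy}-2H-chromen-2-one | O[C@@H]1CC[C@@]2(C)[C@H](COc3ccc4ccc(=O)oc4c3)C(C)=CC(=O)[C@@H]2C1(C)C | intermediate
21 | 7-{[(1R,4aS,6R,8aS)-6-(acetyloxy)-2,5,5,8a-tetramethyl-4-oxo-1,4,4a,5,6,7,8,8a-octahydronaphthalen-1-yl]methoxy}-2H-chromen-2-one | CC(=O)O[C@@H]1CC[C@@]2(C)[C@H](COc3ccc4ccc(=O)oc4c3)C(C)=CC(=O)[C@@H]2C1(C)C | target

**Totals**

Total step count: 14
Longest linear sequence: 14 steps (1 to 21); compounds 4, 10 and 17 enter directly as purchased.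

**Steps most likely to fail**

Step 9. The cycloaddition may be too slow at a trisubstituted dienophile next to a quaternary carbon, so that hydrolysis or isomerisation of the silyl enol ether outruns ring closure. Endo and facial selectivity may also be eroded at the temperature required, since the equatorial preference of a silyloxy group is small. A shortfall at C5 alone may still be repairable at the stage of 19, where C5 is alpha to the ketone. The fallback replaces the pericyclic closure by a stepwise ionic one that forms the same two bonds. It sets out from enone 13: LiN(SiMe3)2 in THF (−78 °C to rt) should deprotonate C5 to the cross-conjugated lithium dienolate, which closes ring A by conjugate addition to C10. The ester enolate so formed then closes ring B by conjugate addition to C8 (intramolecular double Michael reaction). Protonation should give the ketone methyl (1R,2R,4aS,6R,8aR)-6-[(tert-butyldimethylsilyl)oxy]-2,5,5,8a-tetramethyl-4-oxodecahydronaphthalene-1-carboxylate F1. Kinetic enolisation of F1 at C7, the only methylene beside the C6 carbonyl, with LiN(SiMe3)2 and TESCl in THF at −78 °C returns to 15. A different configuration at C8 would be of no consequence, since that centre is removed in step 12.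

Step 11. Transfer of the triethylsilyl group from the enol ether to the acidic phenol may occur, with loss of the regiodefined masked ketone. Substitution may also be slow at a primary carbinol crowded by the quaternary C10 and the C8 methyl group. The fallback inverts the order of events so that no silyl enol ether meets the phenol. It sets out from 16: Pd(OAc)2 in MeCN (Saegusa–Ito oxidation at the alcohol stage) should give {(1R,4aS,6R,8aS)-6-[(tert-butyldimethylsilyl)oxy]-2,5,5,8a-tetramethyl-4-oxo-1,4,4a,5,6,7,8,8a-octahydronaphthalen-1-yl}methanol F2. Mitsunobu etherification of F2 with 17 (PPh3, DIAD, toluene, rt to 50 °C) then comes back to the route at 19, so that step 12 is no longer needed.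

Step 12. Protodesilylation of the enol ether by the acetic acid formed may give the saturated ketone instead of palladation. Syn beta-hydride elimination from the hindered tertiary C8–H may also be slow. The fallback uses selenoxide elimination in place of palladium. It sets out from 18: PhSeCl in CH2Cl2 at −78 °C should react at C7 of the silyl enol ether from the face opposite the two axial methyl groups to give 7-{[(1R,2S,3R,4aS,6R,8aS)-6-[(tert-butyldimethylsilyl)oxy]-2,5,5,8a-tetramethyl-4-oxo-3-(phenylselanyl)decahydronaphthalen-1-yl]methoxy}-2H-chromen-2-one F3. Oxidation of F3 with H2O2 and pyridine in CH2Cl2 at 0 °C and syn elimination of the selenoxide across C7–C8 (the C8–H lies on the same face as selenium) comes back to the route at 19.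

**Further compounds**

F1 | step 9 | methyl (1R,2R,4aS,6R,8aR)-6-[(tert-butyldimethylsilyl)oxy]-2,5,5,8a-tetramethyl-4-oxodecahydronaphthalene-1-carboxylate | CC(C)(C)[Si](C)(C)O[C@@H]1CC[C@@]2(C)[C@H](C(=O)OC)[C@H](C)CC(=O)[C@@H]2C1(C)C
F2 | step 11 | {(1R,4aS,6R,8aS)-6-[(tert-butyldimethylsilyl)oxy]-2,5,5,8a-tetramethyl-4-oxo-1,4,4a,5,6,7,8,8a-octahydronaphthalen-1-yl}methanol | CC(C)(C)[Si](C)(C)O[C@@H]1CC[C@@]2(C)[C@H](CO)C(C)=CC(=O)[C@@H]2C1(C)C
F3 | step 12 | 7-{[(1R,2S,3R,4aS,6R,8aS)-6-[(tert-butyldimethylsilyl)oxy]-2,5,5,8a-tetramethyl-4-oxo-3-(phenylselanyl)decahydronaphthalen-1-yl]methoxy}-2H-chromen-2-one | CC(C)(C)[Si](C)(C)O[C@@H]1CC[C@@]2(C)[C@H](COc3ccc4ccc(=O)oc4c3)[C@H](C)[C@@H]([Se]c3ccccc3)C(=O)[C@@H]2C1(C)C
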